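The data are calculated with constants of no real substance, noise included.

- Grey holds more partner than teal, yet it ends with less catalysed material: open intermediate plus target reads 17.0% against 24.0% at 12.0 h. So I picture substrate with two exits: free catalyst opens it to open intermediate, or partner takes it straight to uncatalysed product, which nobody read.

| flask | substrate | partner | free catalyst | remark | time |
|---|---|---|---|---|---|
| teal | 20 mM | 22 mM | 20 µM | run made earlier |  |
| grey | 20 mM | 79 mM | 20 µM | run made earlier |  |
| Sunday's | 20 mM | 15.0 mM | 20 µM |  | 12 h |
| Saturday's | 20 mM | 25.0 mM | 20 µM |  | 12 h |
| Friday's | 20 mM | 40.0 mM | 20 µM |  | 12 h |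
| Monday's | 20 mM | 50.0 mM | 20 µM |  | 12 h |

| run | time / h | open intermediate / % | target / % |
|---|---|---|---|
| teal | 1.00 | 4 | 2 |
| teal | 2.00 | 5 | 1 |
| teal | 5.00 | 15 | 3 |
| teal | 12.0 | 18 | 6 |
| grey | 1.00 | 3 | 2 |
| grey | 2.00 | 5 | 0 |
| grey | 5.00 | 11 | 2 |
| grey | 12.0 | 9 | 8 |

(standard deviation of a reading: 1.5 percentage points)

- on the list of suspects stand: substrate + free catalyst -> free catalyst + open intermediate; free catalyst + open intermediate <-> catalyst intermediate; partner + catalyst intermediate -> free catalyst + target; 2 free catalyst <-> resting dimer; substrate + partner -> uncatalysed product
- "hardly changes" means that all values lie within two and a half points (for a concentration: within two and a half percent of the largest)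

- amount of open intermediate at the end, in percent of the substrate charged for Sunday's, Saturday's, Friday's, Monday's, in this order
- how that number moves from the first to the last of them (falls all the way / falls, then rises / hardly changes / rises all the way / rises, then falls)

- Teal's readings at 5.00 h give an opening rate of 0.0360 /h, a fraction of substrate per hour. If grey has levelled off, its catalysed yield equals opening rate over total loss rate, so substrate there disappears at 0.212 /h.
- But has grey levelled off? At 12.0 h it has had 2.54 lifetimes, leaving 7.86% unfinished, so I correct the total loss rate to 0.195 /h.
- Subtracting the opening rate and dividing by grey's partner gives the drain constant, the pseudo-first-order rate of the uncatalysed exit per unit of [partner], 0.00201 /mM/h. Its use is the drain share, drain rate over total loss rate, which says where reacted substrate goes.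
- Does target vary with partner? Teal and grey differ by 2 percentage points, less than the 2.1 points scatter of such a difference, so I subtract their mean, 7.00%, everywhere.
- My row for [partner] rising from 15.0 mM to 50.0 mM is 22.8%, 19.9%, 16.3% and 14.2%.
- Yet the same reckoning gives teal 27.7% catalysed material against the 24.0% read, so my low-partner end is probably high. That gap of 3.7 points is smaller than the row's fall of 8.6 points, so I keep the downward direction.
- The forecast, a separate judgement whose figures differ from mine, gives 21%, 19%, 15% and 12.5%, and its shape is falls all the way: “falling throughout is most likely”.
- The flasks give 19.8%, 18.5%, 16.2% and 14.8%, and the shape is falls all the way.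

    substrate + free catalyst → free catalyst + open intermediate (k = 2650 /M/h)
    free catalyst + open intermediate ⇌ catalyst intermediate (K = 980 /M, k = 4560 /M/h)
    partner + catalyst intermediate → free catalyst + target (k = 1360 /M/h)
    2 free catalyst ⇌ resting dimer, settled at all times (K = 16600 /M)
    substrate + partner → uncatalysed product (k = 1.91 /M/h)

- At the end of Monday's flask, uncatalysed product stands at 53.3% against 14.8% open intermediate and 6.74% target, which makes 71.2% of the reacted substrate, beside a drain share of 73.6% from the drain constant. In Sunday's flask the same figures are 45.3% and 45.6%, and at 12.0 h open intermediate there is still made 2.14 times faster than it is used up.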